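Litres per mole per second were the unit in which this flask shared out its reagent: 160 L mol⁻¹ s⁻¹ to the starting material against 48 L mol⁻¹ s⁻¹ to the partner.

starting material 1.0 mM; partner 1.00 mM; reagent 1.50 mM; capture agent 0.300 mM; time 40 min

    starting material + reagent → open intermediate (k1 = 160 L mol⁻¹ s⁻¹)
    reagent + partner → second intermediate (k2 = 48 L mol⁻¹ s⁻¹)
    open intermediate + second intermediate → target (k3 = 22 L mol⁻¹ s⁻¹)
    2 open intermediate → homo product (k4 = 41 L mol⁻¹ s⁻¹)
    second intermediate + capture agent → trapped intermediate (k5 = 9.2 L mol⁻¹ s⁻¹)
    reagent + target → over-reaction product (k6 = 0.81 L mol⁻¹ s⁻¹)

- a species is counted by the starting material in it: one homo product counts as two
- a doubled species enters its step squared and goes two at a time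
- the reaction counts as stopped when no species that holds the starting material changes by six tenths of a point or more over the second half of the time
- run time (flask): 40 min

1. which holds at 40 min: what has brought the reaction to rest, or that it has not come to rest (all of the starting material has reacted / it is still moving / the reagent has run out first / the partner has run out first / forward and back rates have come level)
2. target at 40 min, in percent of the starting material charged
3. homo product at 40 min, in percent of the starting material charged
4. amount of target if the flask were left three thousand times as long, in percent of the starting material charged

1. On the fastest rung I set the reagent's half-life by step 1 alone, 0.0722 min, beside 0.24 min by step 2 alone; both were shorter than the 4.2 min of capture. The two takers offered 2.00 mM against 1.50 mM of reagent, so I expected the reagent to be the limiting reagent.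

2. Let a and d be the fractions of starting material and partner left. Both steps carry the same reagent concentration, so it cancels from the ratio of their logarithmic losses, and a = d^S, where S, the selectivity factor, is the ratio of the two rate constants for the reagent, 3.33.

3. With equal charges, spending the reagent on these two steps gave a + d = h, with h = 0.500. I treated a as the small correction: setting d = h gave a first value g = 9.92%, and linearising (h − a)^S gave a = g/(1 + Sg/h) = 5.97%, leaving d at 44.0%.

4. Next came the open intermediate, with 0.203 min as its first half-life by step 4 if its concentration equalled the starting charge. Then came capture, and last step 6, whose 9.5 min was longer than the reagent's half-life. My reckoning stopped here, with 94.0% of the starting material passing on and no hand figure for its split.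

The forecast went further: the reagent has run out first, with 23% target, 70.5% homo product and 23% on long standing, since “no reagent remains for over-reaction”.

The flask gave the reagent has run out first, with 23.4% target, 70.1% homo product and 23.4% on long standing. Over the second half of the time no species holding the starting material moved by more than 0.1 percentage points, with the reagent at 0% of its charge, while in this flask capture went on and the capture agent fell from 18.1% to 8.75% of its charge. In this flask the partner reading of 43.7%, raised to the power S, gives 6.34%, beside 6.34% of starting material. In the neighbour charged with 4.0 mM of partner, 77.0% of the partner stood at the end; the same power gives 41.9%, and that flask held 41.9% of its starting material.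

(The numbers stand for no real mixture.)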